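The earlier runs and the new flask stem from a simulated flask with made-up constants; noise was put on by code.

Time was what I had to bridge first: this flask is asked about at 20 h, and the runs so far stop at 2.50 h and 8.00 h.

| flask | substrate | gas phase | remark | time |
|---|---|---|---|---|
| north | 0.29 M | 95 mM (held) | the very flask that is asked about, followed so far |  |
| north-west | 0.19 M | 95 mM (held) | run made earlier |  |
| flask | 0.29 M | 95 mM (held) |  | 20 h |

| north: time / h | north: target / % | north-west: time / h | north-west: target / % |
|---|---|---|---|
| 0.667 | 2 | 0.667 | 0 |
| 1.33 | 0 | 1.33 | 0 |
| 2.00 | 2 | 3.00 | 5 |
| 2.50 | 4 | 8.00 | 14 |

(standard deviation of a reading: 1.5 percentage points)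

- at the start none of the gas phase is in solution

- midnight: doubling the transfer coefficient of the gas phase, all else as stated
- noon: doubling the saturation concentration of gas phase, all else as stated

- how much target there is at 20 h, in percent of the substrate charged
- the change that raises the amount of target at 20 h, in percent of the substrate charged most ("none" if none brings more than 2 percentage points) (midnight / noon / none)
- amount of target at 20 h, in percent of the substrate charged, after midnight

As the zero of my scale I took the plain case, pseudo-first-order in substrate: equal dissolved gas at either charge, so that the percent of the charge turned over per hour doesn't depend on the charge. Both runs read zero at 1.33 h, so I took this reading, with its scatter, as the filling time T of the liquid, 1.33 h. From there to the last north-west reading the line climbs at 0.0210 h⁻¹; this s, the fraction of the charge turned over per hour once the liquid has filled, is what I carried. On the north run it gave 2.46% at 2.50 h, against 4% read, a gap about the size of the scatter.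

Carried straight to 20 h, the line gave 39.2%. But substrate thins, so I used 1 − exp(−s(t − T)) and committed to 32.4% of target. If the rate follows dissolved gas, noon raises s, while midnight merely shortens T to 0.665 h, giving 33.4%; I chose noon.

The weak link was the equal gas. I reforged it as a balance: the north flask draws s·c(substrate) = 6.09 mM h⁻¹, so over T the deficit is 8.52% of saturation. That deficit grows in step with T, and T rests on one zero reading, so the early curve is what to watch.

The forecast gave 28%, noon, and 29% after midnight, reading that the “liquid therefore stays near saturation”.

The flask gave 32.0% at 20.0 h, noon as the best change with a gain of 10 percentage points, and 37.4% after midnight.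

    gas phase ⇌ dissolved gas, rate k1*(csat - [dissolved gas]) (kL = 0.00320 min⁻¹)
    substrate + dissolved gas → target (k = 0.00880 M⁻¹ min⁻¹)
    dissolved gas + target → over-reacted product (k = 0.00500 M⁻¹ min⁻¹)
    dissolved gas + target → over-reaction product (k = 0.00150 M⁻¹ min⁻¹)

The flask's dissolved gas stood at 0.0558 M at 20.0 h, a deficit of 41.3%, larger than the 8.52% I had reckoned on the full charge, while the flask's substrate loss of 38.6% lay close to the straight line's 39.2%. The neighbour charged with 0.72 M, on which s gives that same line, held 0.0337 M of dissolved gas and lost 27.0% of its substrate.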